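**Late rates.** Late in Sunday's run, at 15.0 min, 44.3 % of the starting material is left. We reckon in exposure, the natural logarithm of charge over what is left (the time integral of a pseudo-first-order constant), which reads 0.814 there. Tuesday's run, at the same temperature with more second substrate, reads 0.499, so exposure falls as second substrate to the power 0.620.

all flasks: free catalyst 0.15 mM
- Sunday's: starting material 0.15 M; second substrate 0.15 M; partner 0.30 M; temperature −5 °C; run made earlier
- Wednesday's: starting material 0.15 M; second substrate 0.21 M; partner 0.30 M; temperature 6 °C; run made earlier
- Tuesday's: starting material 0.15 M; second substrate 0.33 M; partner 0.30 M; temperature −5 °C; run made earlier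
- birch: starting material 0.15 M; second substrate 0.150 M; partner 0.300 M; temperature 0 °C; everything together at the start; time 15 min
- oak: starting material 0.15 M; second substrate 0.150 M; partner 0.300 M (fed, over 10 min); temperature 0 °C; all else is in the flask from the start; the feed brings no volume worth counting; time 15 min
- maple: starting material 0.15 M; second substrate 0.150 M; partner 0.300 M (in portions, 5, over 10 min); temperature 0 °C; first portion at the start, last at 10 min; time 15 min
- ash: starting material 0.15 M (fed, over 10 min); second substrate 0.150 M; partner 0.300 M; the addition at −20 °C, then warmed to 0 °C; the feed brings no volume worth counting; time 15 min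
- larch: starting material 0.15 M; second substrate 0.150 M; partner 0.300 M; everything together at the start at −20 °C, warmed to 0 °C at 10 min; time 15 min

| run | time / min | target / % | starting material / % |
|---|---|---|---|
| Sunday's | 3.00 | 20.7 | 80.8 |
| Sunday's | 6.00 | 33.3 | 67.0 |
| Sunday's | 10.0 | 46.2 | 53.7 |
| Sunday's | 12.0 | 49.6 | 49.2 |
| Sunday's | 15.0 | 56.3 | 44.3 |
| Wednesday's | 1.33 | 16.5 | 83.0 |
| Wednesday's | 2.50 | 27.4 | 72.6 |
| Wednesday's | 4.00 | 37.0 | 63.9 |
| Wednesday's | 8.00 | 50.4 | 49.0 |
| Wednesday's | 15.0 | 62.8 | 37.0 |
| Tuesday's | 3.00 | 12.5 | 87.5 |
| Tuesday's | 6.00 | 21.5 | 77.9 |
| Tuesday's | 10.0 | 31.4 | 69.4 |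
| Tuesday's | 12.0 | 34.8 | 66.4 |
| Tuesday's | 15.0 | 39.7 | 60.7 |

(readings scatter by 0.5 percentage points)

- which flask leads in amount of target, in percent of the starting material charged ("all alike" within 1.5 percentage points) (birch / oak / maple / ash / larch / all alike)
- how much target is there at the end, in percent of the starting material charged: birch
- how much target is there at the end, in percent of the starting material charged: oak
- how much target is there at the end, in percent of the starting material charged: maple
- how much target is there at the end, in percent of the starting material charged: ash
- how much target is there at the end, in percent of the starting material charged: larch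

- steps that have been proposed: catalyst intermediate B -> spent catalyst; second substrate + free catalyst <-> catalyst intermediate B; partner <-> dormant form; partner + catalyst intermediate B -> free catalyst + second product; starting material + free catalyst <-> catalyst intermediate A; partner + catalyst intermediate A -> free catalyst + target

**The chain.** Taking that reading as 0.667, Wednesday's run, brought back to Sunday's second substrate, reads 1.24. Interpolating the logarithm of exposure in temperature gives 0.987 at 0 °C, so birch should end near 62.7 % target.

Oak's steady feed and maple's equal portions both delay partner by 5.00 min on average. Those flasks therefore get 0.667 of a batch's partner-minutes, counting partner as unconsumed, and we call this the partner-time share. Multiplying exposure by the share gives 48.2 % target for each.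

**Weak link.** That step assumes exposure proportional to partner-minutes, yet every run so far has the same partner. If exposure went as the square root of partner-minutes instead, the same chain gives 55.3 %, so we commit to oak and maple between these two figures.

**The forecast.** It names birch as leader, with 61 % there, 42 % for oak, 43 % for maple, 43 % for ash and 47 % for larch, reasoning “Feeding partner halves its exposure over 10 min”. Our lower figure for oak and maple, 48.2 %, stands higher than its own.

**The flasks.** Birch leads with 64.3 %, then oak 50.9 %, maple 50.1 %, larch 46.9 % and ash 42.3 %.

    catalyst intermediate B → spent catalyst (k = 0.0112 min⁻¹, Ea = 81.0 kJ mol⁻¹)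
    second substrate + free catalyst ⇌ catalyst intermediate B (K = 600 M⁻¹, k = 513 M⁻¹ min⁻¹, Ea = 41.0 kJ mol⁻¹, ΔH = 36.0 kJ mol⁻¹)
    partner ⇌ dormant form (K = 0.560, k = 0.0342 min⁻¹, Ea = 84.0 kJ mol⁻¹, ΔH = −4.00 kJ mol⁻¹)
    partner + catalyst intermediate B → free catalyst + second product (k = 204 M⁻¹ min⁻¹, Ea = 37.0 kJ mol⁻¹)
    starting material + free catalyst ⇌ catalyst intermediate A (K = 2.30 M⁻¹, k = 3230 M⁻¹ min⁻¹, Ea = 45.0 kJ mol⁻¹, ΔH = 12.0 kJ mol⁻¹)
    partner + catalyst intermediate A → free catalyst + target (k = 6340 M⁻¹ min⁻¹, Ea = 46.0 kJ mol⁻¹)
    (constants at 0 °C)

**Share applied.** Oak stands 8.9 percentage points above the forecast. In birch at 3.90 min, catalyst intermediate A falls back 1.1 times as fast as it goes on to target. Birch's exposure is 1.03 and oak's is 0.710, a ratio of 0.689 against the share of 0.667. For maple, the share times birch's exposure gives 49.7 % target, and maple holds 50.1 %.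

The numbers in the tables are calculated with made-up constants; scatter was added.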